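The readings are calculated on assumed constants; the scatter is artificial.

The target is slow. The west run reads 2.6% of it at 48.0 h, and the south-west run reads 5.2% at 48.0 h, while the starting material stands at 1.4% and 0% at those times.

the same everywhere: starting material 0.050 M

| run | partner | second reagent | third reagent | remark | time |
|---|---|---|---|---|---|
| west | 0.055 M | 0.040 M | 0.20 M | run made earlier |  |
| south-west | 0.055 M | 0.095 M | 0.20 M | run made earlier |  |
| Saturday's | 0.0550 M | 0.0650 M | 0.200 M |  | 50 h |
| Sunday's | 0.0550 M | 0.130 M | 0.200 M |  | 50 h |

| run | time / h | target / % | starting material / % |
|---|---|---|---|
| west | 2.50 | 0.2 | 67.0 |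
| west | 8.00 | 0.4 | 33.8 |
| west | 15.0 | 0.1 | 17.5 |
| west | 20.0 | 0.9 | 10.8 |
| west | 30.0 | 1.7 | 4.9 |
| west | 40.0 | 1.7 | 2.7 |
| west | 48.0 | 2.6 | 1.4 |
| south-west | 8.00 | 0 | 22.3 |
| south-west | 15.0 | 0.5 | 7.7 |
| south-west | 20.0 | 0.7 | 3.8 |
| south-west | 30.0 | 2.8 | 1.2 |
| south-west | 40.0 | 3.9 | 0.5 |
| south-west | 48.0 | 5.2 | 0 |

(readings scatter by 0.3 percentage points)

- in percentages every species weighs as the starting material in it: one side product B counts as two
- the earlier runs were read with a standard deviation of 0.3 percentage points
- candidate steps: starting material + partner -> intermediate A; third reagent + intermediate B -> target; second reagent + intermediate A -> intermediate B; starting material + target -> side product B; starting material + second reagent -> side product A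

1. which of the two there is more of at the end, Saturday's (target / side product A)
2. which of the two there is more of at the end, Sunday's (target / side product A)
3. amount of target at the end, in percent of the starting material charged, Saturday's
4. amount of target at the end, in percent of the starting material charged, Sunday's

I turn the question round. For the opposite outcome, the target has to end above side product A, so the fraction of the starting material that goes to side product A has to lie under the target's own fraction. I need that side share, and this reckoning is my own.

The two runs charge the same partner. They differ in second reagent, 0.800 and 1.90 equivalents of the starting material's charge. I treat the decay over the first 8.00 h as pseudo-first-order, with second reagent taken as charged. The fraction left then gives a constant of 0.136 h⁻¹ for the west run and 0.188 h⁻¹ for the south-west run. Their difference per equivalent of second reagent is the side rate 0.0473 h⁻¹.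

The side share of a flask is this side rate times its equivalents, over its decay constant, which I extend along the same line from the west run. Saturday's flask gets 38.6% and Sunday's flask 55.7%. The higher of the two last target readings is 5.2%, in the south-west run at 48.0 h. Saturday's share is 7.42 times that reading and Sunday's share 10.7 times, while Sunday's flask charges 1.37 times the second reagent of the south-west run. Both shares stand above that reading, so I commit to side product A in both flasks.

The forecast says side product A for Saturday's and side product A for Sunday's, with 4% and 7.6% of target: “Side product A dominates in both runs.” It puts the direct loss to side product A at roughly 20 to 35 percent, which differs from my shares.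

Saturday's flask ends with 37.4% of side product A and 4.49% of target, and Sunday's with 53.1% and 7.05%, so the forecast holds.

    starting material + partner → intermediate A (k = 2.50 M⁻¹ h⁻¹)
    third reagent + intermediate B → target (k = 0.0726 M⁻¹ h⁻¹)
    second reagent + intermediate A → intermediate B (k = 0.154 M⁻¹ h⁻¹)
    starting material + target → side product B (k = 0.839 M⁻¹ h⁻¹)
    starting material + second reagent → side product A (k = 1.04 M⁻¹ h⁻¹)

On Saturday's flask, intermediate A still holds 46.5% at 50.0 h. The neighbour flask is Sunday's with 0.052 M of second reagent. The side rate gives it a share of 33.5%, and it holds 32.7% of side product A at 50.0 h.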